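Readings and results are simulated from invented constants, and the scatter is random.

3 questions stand on this flask, and I carry one number through them.

in all of them: left-handed substrate 0.25 M; right-handed substrate 0.25 M
- oak: solid reagent 0.55 M; free catalyst 39 mM; impurity 20 mM; run made earlier
- cedar: solid reagent 0.55 M; free catalyst 62 mM; impurity 20 mM; run made earlier
- larch: solid reagent 0.55 M; free catalyst 28 mM; impurity 40 mM; run made earlier
- flask: solid reagent 0.550 M; free catalyst 28 mM; impurity 20 mM; time 3.0 min

| run | time / min | left-handed product / % | right-handed product / % |
|---|---|---|---|
| oak | 0.167 | 3 | 3 |
| oak | 0.500 | 8 | 7 |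
| oak | 0.833 | 17 | 9 |
| oak | 1.33 | 28 | 12 |
| oak | 2.00 | 35 | 17 |
| oak | 2.50 | 42 | 24 |
| cedar | 0.417 | 16 | 9 |
| cedar | 0.833 | 29 | 14 |
| cedar | 1.33 | 39 | 22 |
| cedar | 1.50 | 40 | 24 |
| cedar | 2.00 | 54 | 28 |
| cedar | 2.50 | 55 | 28 |
| larch | 0.500 | 1 | 0 |
| larch | 1.00 | 0 | 1 |
| larch | 1.33 | 1 | 0 |
| larch | 2.00 | 0 | 1 |
| larch | 2.50 | 1 | 1 |

(standard deviation of a reading: 1.5 percentage points)

- free catalyst is single-handed; left-handed substrate and right-handed substrate are mirror images of each other, charged as a racemate, each of them at the stated concentration
- given per volume of solution although it is solid: solid reagent
- the analysis behind the earlier runs scatters by 1.5 percentage points, standard deviation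
- at the start none of the solid reagent is in solution
- an excess is the difference of the two amounts in percent of their sum
- an excess is below zero if the other one leads

* left-handed product and right-handed product together, in percent of the left-handed substrate and right-handed substrate charged together, at 3.0 min
* excess of left-handed product over right-handed product in the product at 3.0 min
* whether the exchange between left-handed substrate and right-handed substrate keeps pace with the reaction: how far the product's excess at 3.0 min gets from its value without exchange to its value with instant exchange (above 80 % keeps pace, below 20 % hardly takes part, else lags behind)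

Cedar's reading at 0.833 min gives a product ratio of 2.07, which I take as the selectivity factor. If the two substrates stay level, the product's excess is that factor less one over that factor plus one, 34.9 %. Staying level needs right-handed substrate to cross over. Dividing the crossing rate by the product rate drops time out: per unit of product, 0.174 must cross, the crossing share.

Now the question turned round: what would the readings show if exchange hardly took part? Without exchange, the same division says the left-handed substrate remaining, as a fraction of its own charge, would equal the right-handed fraction raised to the selectivity factor. Cedar's last 28 % of right-handed product would then go with 40.9 % of left-handed product. Cedar reads 55 %, a gap of 14 percentage points, so I take it that exchange takes part in cedar. Oak, with less free catalyst, still reads a ratio of 2.06 at 2.00 min, so I don't tie exchange to the catalyst.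

Larch reads about zero with impurity above its catalyst, so I subtract impurity from catalyst one for one. Scaling oak's pseudo-first-order constant 0.432 min⁻¹ to this flask's free catalyst gives 0.182 min⁻¹, so y is 42.0 %. This flask then needs 0.0244 min⁻¹ of the charge crossing on average, less than cedar's 0.0579 min⁻¹. I commit to an excess of 34.9 % and to exchange keeping pace.

The forecast says 42 %, 36 % and lags behind, holding that “exchange probably scales with catalyst and is weak here”. The flask gives 43.2 %, 32.5 % and keeps pace, 90 % of the way.

    coupling partner + free catalyst + left-handed substrate → free catalyst + left-handed product (k = 54.0 L² mol⁻² s⁻¹)
    coupling partner + free catalyst + right-handed substrate → free catalyst + right-handed product (k = 27.0 L² mol⁻² s⁻¹)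
    left-handed substrate ⇌ right-handed substrate (k = 0.0550 s⁻¹)
    2 coupling partner → self-condensation product (k = 0.130 L mol⁻¹ s⁻¹)
    free catalyst + impurity → spent catalyst (k = 260 L mol⁻¹ s⁻¹)
    solid reagent ⇌ coupling partner, rate k6*(cs6 - [coupling partner]) while solid is left; crystals form when [coupling partner] > cs6 (solubility = 11.0 mM, k = 1.00 s⁻¹)

At 3.00 min this flask holds 28.1 % left-handed and 28.7 % right-handed substrate, and the left-handed step uses coupling partner 2.0 times as fast as the right-handed one. The crossing share asks 7.53 % of the charge, and up to the asked time a net 6.75 % crossed from right-handed to left-handed substrate. In the neighbour with 0.048 M of free catalyst, the share asks 14.4 % for its 82.5 % of product. That neighbour gives an excess of 31.0 %, with 8.43 % left-handed and 9.03 % right-handed substrate.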